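**Target:** (1R)-1-[(2R,4S,5S)-4-hydroxy-5-pentyloxolan-2-yl]dec-9-en-1-yl dodecanoate. On the C19 chain this is 6S,7S,9R,10R, with a 2,3-cis-2,5-trans tetrahydrofuran.

Convention used below: chain locants C1–C19 run from the pentyl CH3 (C1) to the vinyl CH2 (C19). C6 and C9 are the ring carbons on oxygen, C7 is the ring carbinol, C10 the ester carbinol.

## Retrosynthetic overview

1. Target 28 comes from tetrahydrofuranol 22 (C7-OH free, C10-OTBS) by a protecting-group interchange: PMB on O7, TBS off, dodecanoyl on O10, PMB off.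
2. The only ring, the tetrahydrofuran, is closed last among the skeletal events: 5-exo SN2 attack of the C9 hydroxyl on the C6 chloride of chlorodiol 21, with inversion at C6.
3. 21 comes from ketochlorohydrin 19 by 1,3-syn reduction; 19 is made by the key C7–C8 bond formation, an intermolecular lithium aldol between methyl ketone 13 (C8–C19) and (R)-2-chloroheptanal 17 (C1–C7).
4. 13 comes from undec-10-enoyl chloride by Evans α-hydroxylation (sets C10). 17 comes from (E)-oct-2-en-1-ol by Sharpless epoxidation, C3 chloride opening and glycol cleavage (sets C6).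

## Route

Step 1
Reactants: 1 (4R)-4-benzyl-1,3-oxazolidin-2-one; 2 undec-10-enoyl chloride
Product: 4 (4R)-4-benzyl-3-(undec-10-enoyl)-1,3-oxazolidin-2-one, via lithium oxazolidinide 3 (not isolated)
Conditions: n-BuLi, THF, −78 °C; then 2, −78 → 0 °C
Reagents that add atoms: none
Why: N-acylation of the lithiated Evans auxiliary by the acid chloride is fast and clean and leaves the terminal alkene untouched.

Step 2
Reactants: 4 (4R)-4-benzyl-3-(undec-10-enoyl)-1,3-oxazolidin-2-one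
Product: 6 (4R)-4-benzyl-3-[(2R)-2-hydroxyundec-10-enoyl]-1,3-oxazolidin-2-one, via sodium Z-enolate 5 (not isolated)
Conditions: NaN(SiMe3)2, THF, −78 °C; 2-(phenylsulfonyl)-3-phenyloxaziridine, −78 °C; AcOH quench at −78 °C
Reagents that add atoms: 2-(phenylsulfonyl)-3-phenyloxaziridine (Davis oxaziridine), O=S(=O)(c1ccccc1)N1OC1c1ccccc1
Why: Evans electrophilic enolate hydroxylation, in which the chelated Z-enolate is oxidised on the face opposite the (R)-benzyl group, setting C10 as R (the same facial sense as Evans alkylation).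

Step 3
Reactants: 6 (4R)-4-benzyl-3-[(2R)-2-hydroxyundec-10-enoyl]-1,3-oxazolidin-2-one
Product: 7 (4R)-4-benzyl-3-[(2R)-2-{[tert-butyl(dimethyl)silyl]oxy}undec-10-enoyl]-1,3-oxazolidin-2-one
Conditions: TBSOTf, 2,6-lutidine, CH2Cl2, −78 → 0 °C
Reagents that add atoms: tert-butyldimethylsilyl triflate, CC(C)(C)[Si](C)(C)OS(=O)(=O)C(F)(F)F
Why: Silylation with a silyl triflate and a hindered base protects the α-hydroxyl without the base-induced acyl transfer that free α-hydroxy imides are prone to.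

Step 4
Reactants: 7 (4R)-4-benzyl-3-[(2R)-2-{[tert-butyl(dimethyl)silyl]oxy}undec-10-enoyl]-1,3-oxazolidin-2-one
Product: 9 (2R)-2-{[tert-butyl(dimethyl)silyl]oxy}undec-10-enoic acid, via lithium peroxycarboxylate 8 (not isolated)
Conditions: LiOH, H2O2, THF/H2O (3:1), 0 °C; then Na2SO3; then 1 M HCl
Reagents that add atoms: hydrogen peroxide (as LiOOH), OO
Why: Hydroperoxide-mediated auxiliary hydrolysis attacks only the exocyclic carbonyl even of hindered imides, does not epimerise C10 and releases the auxiliary for reuse.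

Step 5
Reactants: 9 (2R)-2-{[tert-butyl(dimethyl)silyl]oxy}undec-10-enoic acid
Product: 11 (2R)-2-{[tert-butyl(dimethyl)silyl]oxy}-N-methoxy-N-methylundec-10-enamide, via acyl imidazolide 10 (not isolated)
Conditions: 1,1'-carbonyldiimidazole, CH2Cl2, rt; then MeNHOMe·HCl, rt
Reagents that add atoms: N,O-dimethylhydroxylamine hydrochloride, CNOC.Cl
Why: Weinreb amide formation through the acyl imidazolide is a mild amidation that does not racemise the α-silyloxy acid.

Step 6
Reactants: 11 (2R)-2-{[tert-butyl(dimethyl)silyl]oxy}-N-methoxy-N-methylundec-10-enamide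
Product: 13 (3R)-3-{[tert-butyl(dimethyl)silyl]oxy}dodec-11-en-2-one, via magnesium hemiaminal 12 (not isolated)
Conditions: MeMgBr, THF, 0 °C
Reagents that add atoms: methylmagnesium bromide, C[Mg]Br
Why: Weinreb ketone synthesis, where the chelated tetrahedral intermediate survives until work-up, so a single methyl (C8) is added and C10 is not epimerised.

Step 7
Reactants: 14 (E)-oct-2-en-1-ol
Product: 15 [(2S,3S)-3-pentyloxiran-2-yl]methanol
Conditions: Ti(OiPr)4 (5 mol %), L-(+)-diethyl tartrate (6 mol %), t-BuOOH, 4 Å MS, CH2Cl2, −20 °C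
Reagents that add atoms: tert-butyl hydroperoxide, CC(C)(C)OO
Why: Sharpless asymmetric epoxidation of an E-allylic alcohol with L-(+)-tartrate delivers oxygen to the face that gives the (2S,3S)-epoxide, typically in at least 94% ee.

Step 8
Reactants: 15 [(2S,3S)-3-pentyloxiran-2-yl]methanol
Product: 16 (2S,3R)-3-chlorooctane-1,2-diol
Conditions: ClTi(OiPr)3, PhMe, 0 °C → rt
Reagents that add atoms: chlorotitanium triisopropoxide, CC(C)O[Ti](Cl)(OC(C)C)OC(C)C
Why: Titanium-mediated opening of a 2,3-epoxy alcohol, in which the epoxide bound to the titanium alkoxide is attacked by chloride at the distal carbon C3 with inversion, turning 3S-O into the 3R chloride (future C6).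

Step 9
Reactants: 16 (2S,3R)-3-chlorooctane-1,2-diol
Product: 17 (2R)-2-chloroheptanal
Conditions: NaIO4 on silica gel, CH2Cl2, rt; filtered and used at once
Reagents that add atoms: none
Why: Periodate glycol cleavage under neutral conditions removes C1 as formaldehyde without epimerising the α-chloro aldehyde, and any 2-chloro-1,3-diol regioisomer from step 8 is inert and is left behind.

Step 10
Reactants: 13 (3R)-3-{[tert-butyl(dimethyl)silyl]oxy}dodec-11-en-2-one; 17 (2R)-2-chloroheptanal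
Product: 19 (6R,7S,10R)-10-{[tert-butyl(dimethyl)silyl]oxy}-6-chloro-7-hydroxynonadec-18-en-9-one, via lithium enolate 18 (not isolated)
Conditions: LiN(iPr)2, THF, −78 °C; then 17, −78 °C; AcOH quench at −78 °C
Reagents that add atoms: none
Why: Intermolecular lithium aldol joining C1–C7 to C8–C19, in which the kinetic methyl enolate adds to the α-chloroaldehyde through a Cornforth (polar Felkin–Anh) transition state to give the 6,7-anti chlorohydrin (7S), and the cold acidic quench prevents epoxide closure.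

Step 11
Reactants: 19 (6R,7S,10R)-10-{[tert-butyl(dimethyl)silyl]oxy}-6-chloro-7-hydroxynonadec-18-en-9-one
Product: 21 (6R,7S,9R,10R)-10-{[tert-butyl(dimethyl)silyl]oxy}-6-chlorononadec-18-ene-7,9-diol, via diethylboron aldolate 20 (not isolated)
Conditions: Et2BOMe, THF/MeOH (4:1), −78 °C; NaBH4, −78 °C; AcOH; MeOH co-evaporation
Reagents that add atoms: none
Why: Narasaka–Prasad reduction, where hydride adds axially to the six-membered boron chelate to give the 1,3-syn diol (9R), a sense reinforced by the Felkin–Anh preference of the α'-silyloxy centre for the 9,10-syn product; the non-basic work-up spares the chlorohydrin.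

Step 12
Reactants: 21 (6R,7S,9R,10R)-10-{[tert-butyl(dimethyl)silyl]oxy}-6-chlorononadec-18-ene-7,9-diol
Product: 22 (2S,3S,5R)-5-[(1R)-1-{[tert-butyl(dimethyl)silyl]oxy}dec-9-en-1-yl]-2-pentyloxolan-3-ol
Conditions: AgOTf, Ag2O, THF, rt → 50 °C
Reagents that add atoms: none
Why: Silver-assisted 5-exo-tet Williamson-type cyclisation, in which the C9 hydroxyl displaces the activated C6 chloride with inversion (6R-Cl to 6S-O) to give the 2,3-cis-2,5-trans ring, while Ag2O removes acid so the silyl ether survives.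

Step 13
Reactants: 22 (2S,3S,5R)-5-[(1R)-1-{[tert-butyl(dimethyl)silyl]oxy}dec-9-en-1-yl]-2-pentyloxolan-3-ol
Product: 24 tert-butyl({(1R)-1-[(2R,4S,5S)-4-[(4-methoxyphenyl)methoxy]-5-pentyloxolan-2-yl]dec-9-en-1-yl}oxy)dimethylsilane, via sodium alkoxide 23 (not isolated)
Conditions: NaH, 4-methoxybenzyl chloride, Bu4NI (cat.), DMF, 0 °C → rt
Reagents that add atoms: 4-methoxybenzyl chloride, COc1ccc(CCl)cc1
Why: Williamson etherification of the only free hydroxyl (O7), and silyl migration from O10 is geometrically disfavoured because the two oxygens lie on opposite faces of the ring.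

Step 14
Reactants: 24 tert-butyl({(1R)-1-[(2R,4S,5S)-4-[(4-methoxyphenyl)methoxy]-5-pentyloxolan-2-yl]dec-9-en-1-yl}oxy)dimethylsilane
Product: 25 (1R)-1-[(2R,4S,5S)-4-[(4-methoxyphenyl)methoxy]-5-pentyloxolan-2-yl]dec-9-en-1-ol
Conditions: Bu4NF, THF, rt → 40 °C
Reagents that add atoms: none
Why: Fluoride desilylation frees only O10, since the PMB ether, the ring and the alkene are inert to fluoride.

Step 15
Reactants: 25 (1R)-1-[(2R,4S,5S)-4-[(4-methoxyphenyl)methoxy]-5-pentyloxolan-2-yl]dec-9-en-1-ol; 26 dodecanoyl chloride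
Product: 27 (1R)-1-[(2R,4S,5S)-4-[(4-methoxyphenyl)methoxy]-5-pentyloxolan-2-yl]dec-9-en-1-yl dodecanoate
Conditions: Et3N, DMAP (cat.), CH2Cl2, 0 °C → rt
Reagents that add atoms: none
Why: DMAP-catalysed acylation of the single free secondary alcohol places the dodecanoyl group on O10 with retention at C10.

Step 16
Reactants: 27 (1R)-1-[(2R,4S,5S)-4-[(4-methoxyphenyl)methoxy]-5-pentyloxolan-2-yl]dec-9-en-1-yl dodecanoate
Product: 28 (1R)-1-[(2R,4S,5S)-4-hydroxy-5-pentyloxolan-2-yl]dec-9-en-1-yl dodecanoate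
Conditions: DDQ, CH2Cl2/pH 7 buffer (10:1), 0 °C → rt
Reagents that add atoms: none
Why: Oxidative PMB cleavage under neutral conditions leaves the ester and the terminal alkene untouched, and the trans arrangement of O7 and the side chain prevents acyl migration.

## Compound list

1 | (4R)-4-benzyl-1,3-oxazolidin-2-one | O=C1N[C@H](Cc2ccccc2)CO1 | starting material
2 | undec-10-enoyl chloride | C=CCCCCCCCCC(=O)Cl | starting material
3 | lithium (4R)-4-benzyl-2-oxo-1,3-oxazolidin-3-ide (not isolated) | [Li+].O=C1[N-][C@H](Cc2ccccc2)CO1 | intermediate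
4 | (4R)-4-benzyl-3-(undec-10-enoyl)-1,3-oxazolidin-2-one | C=CCCCCCCCCC(=O)N1[C@H](Cc2ccccc2)COC1=O | intermediate
5 | sodium (Z)-enolate of 4 (not isolated) | [Na+].C=CCCCCCCC/C=C(\[O-])N1[C@H](Cc2ccccc2)COC1=O | intermediate
6 | (4R)-4-benzyl-3-[(2R)-2-hydroxyundec-10-enoyl]-1,3-oxazolidin-2-one | C=CCCCCCCC[C@@H](O)C(=O)N1[C@H](Cc2ccccc2)COC1=O | intermediate
7 | (4R)-4-benzyl-3-[(2R)-2-{[tert-butyl(dimethyl)silyl]oxy}undec-10-enoyl]-1,3-oxazolidin-2-one | C=CCCCCCCC[C@@H](O[Si](C)(C)C(C)(C)C)C(=O)N1[C@H](Cc2ccccc2)COC1=O | intermediate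
8 | lithium (2R)-2-{[tert-butyl(dimethyl)silyl]oxy}undec-10-eneperoxoate (not isolated) | [Li+].C=CCCCCCCC[C@@H](O[Si](C)(C)C(C)(C)C)C(=O)O[O-] | intermediate
9 | (2R)-2-{[tert-butyl(dimethyl)silyl]oxy}undec-10-enoic acid | C=CCCCCCCC[C@@H](O[Si](C)(C)C(C)(C)C)C(=O)O | intermediate
10 | 1-[(2R)-2-{[tert-butyl(dimethyl)silyl]oxy}undec-10-enoyl]-1H-imidazole (not isolated) | C=CCCCCCCC[C@@H](O[Si](C)(C)C(C)(C)C)C(=O)n1ccnc1 | intermediate
11 | (2R)-2-{[tert-butyl(dimethyl)silyl]oxy}-N-methoxy-N-methylundec-10-enamide | C=CCCCCCCC[C@@H](O[Si](C)(C)C(C)(C)C)C(=O)N(C)OC | intermediate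
12 | bromomagnesium alkoxide of the methyl adduct of 11 (tetrahedral hemiaminal, not isolated) | C=CCCCCCCC[C@@H](O[Si](C)(C)C(C)(C)C)C(C)(O[Mg]Br)N(C)OC | intermediate
13 | (3R)-3-{[tert-butyl(dimethyl)silyl]oxy}dodec-11-en-2-one | C=CCCCCCCC[C@@H](O[Si](C)(C)C(C)(C)C)C(C)=O | intermediate
14 | (E)-oct-2-en-1-ol | CCCCC/C=C/CO | starting material
15 | [(2S,3S)-3-pentyloxiran-2-yl]methanol | CCCCC[C@@H]1O[C@H]1CO | intermediate
16 | (2S,3R)-3-chlorooctane-1,2-diol | CCCCC[C@@H](Cl)[C@@H](O)CO | intermediate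
17 | (2R)-2-chloroheptanal | CCCCC[C@@H](Cl)C=O | intermediate
18 | lithium enolate of 13 at C1 (not isolated) | [Li+].C=CCCCCCCC[C@@H](O[Si](C)(C)C(C)(C)C)C(=C)[O-] | intermediate
19 | (6R,7S,10R)-10-{[tert-butyl(dimethyl)silyl]oxy}-6-chloro-7-hydroxynonadec-18-en-9-one | CCCCC[C@@H](Cl)[C@@H](O)CC(=O)[C@H](O[Si](C)(C)C(C)(C)C)CCCCCCCC=C | intermediate
20 | O7-diethylboryl derivative (boron chelate) of 19 (not isolated) | CCCCC[C@@H](Cl)[C@@H](OB(CC)CC)CC(=O)[C@H](O[Si](C)(C)C(C)(C)C)CCCCCCCC=C | intermediate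
21 | (6R,7S,9R,10R)-10-{[tert-butyl(dimethyl)silyl]oxy}-6-chlorononadec-18-ene-7,9-diol | CCCCC[C@@H](Cl)[C@@H](O)C[C@@H](O)[C@H](O[Si](C)(C)C(C)(C)C)CCCCCCCC=C | intermediate
22 | (2S,3S,5R)-5-[(1R)-1-{[tert-butyl(dimethyl)silyl]oxy}dec-9-en-1-yl]-2-pentyloxolan-3-ol | C=CCCCCCCC[C@@H](O[Si](C)(C)C(C)(C)C)[C@H]1C[C@H](O)[C@H](CCCCC)O1 | intermediate
23 | sodium alkoxide of 22 (not isolated) | [Na+].C=CCCCCCCC[C@@H](O[Si](C)(C)C(C)(C)C)[C@H]1C[C@H]([O-])[C@H](CCCCC)O1 | intermediate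
24 | tert-butyl({(1R)-1-[(2R,4S,5S)-4-[(4-methoxyphenyl)methoxy]-5-pentyloxolan-2-yl]dec-9-en-1-yl}oxy)dimethylsilane | C=CCCCCCCC[C@@H](O[Si](C)(C)C(C)(C)C)[C@H]1C[C@H](OCc2ccc(OC)cc2)[C@H](CCCCC)O1 | intermediate
25 | (1R)-1-[(2R,4S,5S)-4-[(4-methoxyphenyl)methoxy]-5-pentyloxolan-2-yl]dec-9-en-1-ol | C=CCCCCCCC[C@@H](O)[C@H]1C[C@H](OCc2ccc(OC)cc2)[C@H](CCCCC)O1 | intermediate
26 | dodecanoyl chloride | CCCCCCCCCCCC(=O)Cl | starting material
27 | (1R)-1-[(2R,4S,5S)-4-[(4-methoxyphenyl)methoxy]-5-pentyloxolan-2-yl]dec-9-en-1-yl dodecanoate | C=CCCCCCCC[C@@H](OC(=O)CCCCCCCCCCC)[C@H]1C[C@H](OCc2ccc(OC)cc2)[C@H](CCCCC)O1 | intermediate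
28 | (1R)-1-[(2R,4S,5S)-4-hydroxy-5-pentyloxolan-2-yl]dec-9-en-1-yl dodecanoate | C=CCCCCCCC[C@@H](OC(=O)CCCCCCCCCCC)[C@H]1C[C@H](O)[C@H](CCCCC)O1 | target

## Step count and risks

Total steps: 16. Longest linear sequence: 13 steps (steps 1–6, then 10–16); steps 7–9 form the second branch.

**Step 8 (regioselectivity of the chloride opening).** Chloride may attack C2 as well as C3, and only the C3 product leads to 17. The fallback sets out from 15 and comes back at 16. It raises the oxidation level so that a carboxylate, not an alcohol, directs the opening. Compound 15 is oxidised (RuCl3 cat., NaIO4, CCl4/MeCN/H2O) to (2R,3S)-3-pentyloxirane-2-carboxylic acid F1. F1 is opened with Ti(OiPr)4 and Et2NH2Cl in CH2Cl2, where the titanium carboxylate chelate directs chloride to C3 with inversion, giving (2S,3R)-3-chloro-2-hydroxyoctanoic acid F2. BH3·THF then reduces the acid to diol 16 without touching the alkyl chloride.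

**Step 10 (the aldol union).** The risks are a modest anti:syn ratio, competing enolisation of 13 at the silyloxy-bearing C10, and racemisation or Darzens-type closure of 17. The fallback sets out from 17 and comes back at 25. It keeps the α-chloroaldehyde aldol but uses a simple enone enolate and builds C10–C11 afterwards:
- Compound 17 is added to the lithium enolate of commercial (E)-4-phenylbut-3-en-2-one (LiN(iPr)2, THF, −78 °C) to give (1E,5S,6R)-6-chloro-5-hydroxy-1-phenylundec-1-en-3-one F3.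
- Et2BOMe/NaBH4 gives the syn diol (1E,3R,5S,6R)-6-chloro-1-phenylundec-1-ene-3,5-diol F4.
- AgOTf/Ag2O closes the ring to (2S,3S,5R)-2-pentyl-5-[(E)-2-phenylethenyl]oxolan-3-ol F5.
- NaH and 4-methoxybenzyl chloride give (2S,3S,5R)-3-[(4-methoxyphenyl)methoxy]-2-pentyl-5-[(E)-2-phenylethenyl]oxolane F6.
- OsO4 (cat.), NaIO4 and 2,6-lutidine in dioxane/H2O cleave the styryl group to (2R,4S,5S)-4-[(4-methoxyphenyl)methoxy]-5-pentyloxolane-2-carbaldehyde F7.
- Chelation-controlled addition of non-8-en-1-ylmagnesium bromide (MgBr2·OEt2, CH2Cl2, −78 °C; ring oxygen and aldehyde chelated, threo product) gives 25 after removal of the C10 epimer.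

**Step 12 (the ring closure).** The bulky silyl ether next to the nucleophilic C9 hydroxyl may slow the displacement or be lost to adventitious acid. The fallback sets out from 21 and comes back at 28. It puts the small ester in place before the ring is closed, so the cyclisation gives the target directly:
- Compound 21 is converted (2,2-dimethoxypropane, PPTS, CH2Cl2) into its 7,9-acetonide, tert-butyl({(1R)-1-[(4R,6S)-6-[(1R)-1-chlorohexyl]-2,2-dimethyl-1,3-dioxan-4-yl]dec-9-en-1-yl}oxy)dimethylsilane F8.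
- Bu4NF gives (1R)-1-[(4R,6S)-6-[(1R)-1-chlorohexyl]-2,2-dimethyl-1,3-dioxan-4-yl]dec-9-en-1-ol F9.
- Compound 26 with Et3N and DMAP gives (1R)-1-[(4R,6S)-6-[(1R)-1-chlorohexyl]-2,2-dimethyl-1,3-dioxan-4-yl]dec-9-en-1-yl dodecanoate F10.
- 80% aqueous AcOH at rt removes the acetonide to give (10R,11R,13S,14R)-14-chloro-11,13-dihydroxynonadec-1-en-10-yl dodecanoate F11. It is handled without base to avoid O10 to O9 acyl shift.
- AgOTf/Ag2O in THF closes the ring to 28.

## Further compounds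

F1 | step 8 | (2R,3S)-3-pentyloxirane-2-carboxylic acid | CCCCC[C@@H]1O[C@H]1C(=O)O
F2 | step 8 | (2S,3R)-3-chloro-2-hydroxyoctanoic acid | CCCCC[C@@H](Cl)[C@@H](O)C(=O)O
F3 | step 10 | (1E,5S,6R)-6-chloro-5-hydroxy-1-phenylundec-1-en-3-one | CCCCC[C@@H](Cl)[C@@H](O)CC(=O)/C=C/c1ccccc1
F4 | step 10 | (1E,3R,5S,6R)-6-chloro-1-phenylundec-1-ene-3,5-diol | CCCCC[C@@H](Cl)[C@@H](O)C[C@@H](O)/C=C/c1ccccc1
F5 | step 10 | (2S,3S,5R)-2-pentyl-5-[(E)-2-phenylethenyl]oxolan-3-ol | CCCCC[C@@H]1O[C@@H](/C=C/c2ccccc2)C[C@@H]1O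
F6 | step 10 | (2S,3S,5R)-3-[(4-methoxyphenyl)methoxy]-2-pentyl-5-[(E)-2-phenylethenyl]oxolane | CCCCC[C@@H]1O[C@@H](/C=C/c2ccccc2)C[C@@H]1OCc3ccc(OC)cc3
F7 | step 10 | (2R,4S,5S)-4-[(4-methoxyphenyl)methoxy]-5-pentyloxolane-2-carbaldehyde | CCCCC[C@@H]1O[C@@H](C=O)C[C@@H]1OCc3ccc(OC)cc3
F8 | step 12 | tert-butyl({(1R)-1-[(4R,6S)-6-[(1R)-1-chlorohexyl]-2,2-dimethyl-1,3-dioxan-4-yl]dec-9-en-1-yl}oxy)dimethylsilane | CCCCC[C@@H](Cl)[C@@H]1C[C@@H](OC(C)(C)O1)[C@H](O[Si](C)(C)C(C)(C)C)CCCCCCCC=C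
F9 | step 12 | (1R)-1-[(4R,6S)-6-[(1R)-1-chlorohexyl]-2,2-dimethyl-1,3-dioxan-4-yl]dec-9-en-1-ol | CCCCC[C@@H](Cl)[C@@H]1C[C@@H](OC(C)(C)O1)[C@H](O)CCCCCCCC=C
F10 | step 12 | (1R)-1-[(4R,6S)-6-[(1R)-1-chlorohexyl]-2,2-dimethyl-1,3-dioxan-4-yl]dec-9-en-1-yl dodecanoate | CCCCC[C@@H](Cl)[C@@H]1C[C@@H](OC(C)(C)O1)[C@H](OC(=O)CCCCCCCCCCC)CCCCCCCC=C
F11 | step 12 | (10R,11R,13S,14R)-14-chloro-11,13-dihydroxynonadec-1-en-10-yl dodecanoate | CCCCC[C@@H](Cl)[C@@H](O)C[C@@H](O)[C@H](OC(=O)CCCCCCCCCCC)CCCCCCCC=C
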